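## Retrosynthetic overview

1. Last bond: C8–C9 of the triene by Suzuki–Miyaura coupling of tetronic acid vinyl iodide 19 with dienylboronate 12.
2. 19 comes from the proposed enantioselective C5-alkylation of the dianion of 3-methyltetronic acid 17 with allylic bromide 16, which forms C5–C6 and sets the only stereocentre; 16 comes from propargyl alcohol by carboalumination/iodination and bromination.
3. 12 comes from boron-Takai olefination (C9=C10), Wittig olefination (C11=C12) and Negishi coupling at the C–Br bond of bromo-bisfuran 5.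
4. 5 comes from furan-3-yllithium and 4-bromofurfural, then ionic deoxygenation (furan–CH2–furan link).
5. Rings: none is built. Both furans (1, 2) and the tetronic acid ring (17) are bought; the two furans are joined first (steps 1–2) and the tetronic acid ring is attached last (step 10).

Assumption: the tetramine enantiomer is chosen to give the (S)-product in step 9, and 2, 6, 9, 11 and 17 are taken as catalogue compounds.

Reagent of step 9 ("the tetramine"): C2-symmetric N1,N3-bis[1-phenyl-2-(piperidin-1-yl)ethyl]propane-1,3-diamine, SMILES C(CNC(CN1CCCCC1)c1ccccc1)CNC(CN1CCCCC1)c1ccccc1. It is used as one enantiomer (configuration not encoded in the SMILES) and is recovered by acid extraction.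

## Route

Step 1
Reactants: 1 3-bromofuran; 2 4-bromofuran-2-carbaldehyde
Product: 4 (4-bromofuran-2-yl)(furan-3-yl)methanol (racemic), via furan-3-yllithium 3 (not isolated)
Conditions: n-BuLi (1.05 equiv), THF, −78 °C, 20 min; then 2, −78 °C, 1 h; aq. NH4Cl
Reagents that add atoms: none
Why: Bromine–lithium exchange at −78 °C gives furan-3-yllithium, which adds to the aldehyde (organolithium 1,2-addition) much faster than it exchanges with the ring bromide of 2; the racemic carbinol centre is removed in step 2.

Step 2
Reactants: 4 (4-bromofuran-2-yl)(furan-3-yl)methanol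
Product: 5 4-bromo-2-(furan-3-ylmethyl)furan
Conditions: Et3SiH (4 equiv), CF3CO2H (3 equiv), CH2Cl2, −20 → 0 °C, 30 min; aq. NaHCO3
Reagents that add atoms: none
Why: Ionic hydrogenation: the acid ionises the doubly furyl-stabilised carbinol and excess silane traps the cation by hydride transfer faster than Friedel–Crafts oligomerisation at low temperature, leaving the ring bromide untouched.

Step 3
Reactants: 5 4-bromo-2-(furan-3-ylmethyl)furan; 6 (3-ethoxy-3-oxopropyl)zinc bromide
Product: 7 ethyl 3-[5-(furan-3-ylmethyl)furan-3-yl]propanoate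
Conditions: 6 (1.5 equiv, 0.5 M in THF), Pd(OAc)2 (2 mol %), SPhos (2-dicyclohexylphosphino-2′,6′-dimethoxybiphenyl, 4 mol %), THF, 45 °C, 6 h
Reagents that add atoms: none
Why: Negishi cross-coupling of a primary alkylzinc halide with a heteroaryl bromide; the bulky electron-rich biaryl phosphine drives oxidative addition of zerovalent palladium into the electron-rich furyl C–Br bond and lets reductive elimination outrun beta-hydride elimination, and the ester is inert to the zinc reagent.

Step 4
Reactants: 7 ethyl 3-[5-(furan-3-ylmethyl)furan-3-yl]propanoate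
Product: 8 3-[5-(furan-3-ylmethyl)furan-3-yl]propanal
Conditions: i-Bu2AlH (1.1 equiv), CH2Cl2, −78 °C, 1 h; MeOH, then aq. KNaC4H4O6
Reagents that add atoms: none
Why: Partial reduction of an unhindered ethyl ester with one hydride equivalent at −78 °C is a standard ester-to-aldehyde reduction, and furans are inert to the hydride.

Step 5
Reactants: 8 3-[5-(furan-3-ylmethyl)furan-3-yl]propanal; 9 2-(triphenyl-λ5-phosphanylidene)propanal
Product: 10 (E)-5-[5-(furan-3-ylmethyl)furan-3-yl]-2-methylpent-2-enal
Conditions: 9 (1.3 equiv), toluene, 80 °C, 14 h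
Reagents that add atoms: none
Why: Wittig olefination with a formyl-stabilised ylide gives the (E)-trisubstituted enal (C11=C12), and the product enal is too unreactive toward the ylide for a second olefination to compete.

Step 6
Reactants: 10 (E)-5-[5-(furan-3-ylmethyl)furan-3-yl]-2-methylpent-2-enal; 11 2-(dichloromethyl)-4,4,5,5-tetramethyl-1,3,2-dioxaborolane
Product: 12 2-{(1E,3E)-6-[5-(furan-3-ylmethyl)furan-3-yl]-3-methylhexa-1,3-dien-1-yl}-4,4,5,5-tetramethyl-1,3,2-dioxaborolane
Conditions: 11 (2 equiv), CrCl2 (8 equiv), LiI (4 equiv), THF, 23 °C, 6 h, dark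
Reagents that add atoms: none
Why: Takai–Utimoto boron olefination: the geminal dichromium reagent formed from 11 and divalent chromium adds only 1,2 to the enal carbonyl, and anti elimination sets the new C9=C10 bond E without touching the furans or the existing alkene.

Step 7
Reactants: 13 prop-2-yn-1-ol
Product: 15 (E)-3-iodo-2-methylprop-2-en-1-ol, via dialuminated alkenylalane 14 (not isolated)
Conditions: Me3Al (3 equiv), (C5H5)2ZrCl2 (0.25 equiv), CH2Cl2, 0 → 23 °C, 16 h; then iodine (1.2 equiv), THF, −30 → 0 °C; aq. K2CO3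
Reagents that add atoms: trimethylaluminium C[Al](C)C; iodine [I][I]
Why: Negishi zirconium-catalysed carboalumination adds methyl and aluminium syn across the alkyne with methyl on the internal carbon, and iodinolysis of the alkenyl–aluminium bond with retention fixes the E geometry.

Step 8
Reactants: 15 (E)-3-iodo-2-methylprop-2-en-1-ol
Product: 16 (E)-3-bromo-1-iodo-2-methylprop-1-ene
Conditions: CBr4 (1.2 equiv), PPh3 (1.25 equiv), CH2Cl2, 0 °C, 1 h, dark
Reagents that add atoms: carbon tetrabromide BrC(Br)(Br)Br
Why: Appel bromination: bromide displaces the oxyphosphonium leaving group by SN2 at the primary allylic carbon under neutral conditions that preserve the vinyl iodide and its geometry.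

Step 9
Reactants: 17 4-hydroxy-3-methylfuran-2(5H)-one (3-methyltetronic acid); 16 (E)-3-bromo-1-iodo-2-methylprop-1-ene
Product: 19 (5S)-4-hydroxy-5-[(E)-3-iodo-2-methylprop-2-en-1-yl]-3-methylfuran-2(5H)-one, via dilithium 3-methylfuran-2,4-bis(olate) 18 (not isolated)
Conditions: the tetramine (1.05 equiv, enantiomer giving the (5S)-product), n-BuLi (4.1 equiv), THF, 0 °C, 30 min; then 16 (1.3 equiv), −78 °C, 6 h; aq. HCl (1 M), tetramine recovered from the aqueous layer
Reagents that add atoms: none
Why: Proposed new method: enantioselective C5 (γ) alkylation of an unprotected tetronic acid dianion held in a mixed aggregate with a C2-symmetric chiral dilithium diamide; four equivalents of n-BuLi turn the tetramine into its dilithium diamide and 17 into the planar furan-2,4-diolate 18, whose two O–Li contacts bridge to the amide nitrogens so that the phenyl-bearing backbone shields one face of C5 (the last site deprotonated and therefore the site of SN2 attack), the ring removes any enolate-geometry issue, and alkylation at −78 °C by the reactive allylic bromide is faster than re-deprotonation of the product monoanion, so the C5–C6 bond and the (S)-stereocentre are set in one reagent-controlled event; the closest known reaction types are the enantioselective alkylation of carboxylic acid enediolates with chiral dilithium amides as recoverable non-covalent auxiliaries and the racemic C5 alkylation of lithiated tetronates.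

Step 10
Reactants: 19 (5S)-4-hydroxy-5-[(E)-3-iodo-2-methylprop-2-en-1-yl]-3-methylfuran-2(5H)-one; 12 2-{(1E,3E)-6-[5-(furan-3-ylmethyl)furan-3-yl]-3-methylhexa-1,3-dien-1-yl}-4,4,5,5-tetramethyl-1,3,2-dioxaborolane
Product: 20 (5S)-5-{(2E,4E,6E)-9-[5-(furan-3-ylmethyl)furan-3-yl]-2,6-dimethylnona-2,4,6-trien-1-yl}-4-hydroxy-3-methylfuran-2(5H)-one
Conditions: 12 (1.2 equiv), PdCl2(dppf) ([1,1′-bis(diphenylphosphino)ferrocene]palladium dichloride, 5 mol %), aq. K3PO4 (4 equiv), THF, 23 °C, 4 h, dark, argon; then aq. NaH2PO4 to pH 4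
Reagents that add atoms: none
Why: Suzuki–Miyaura alkenyl–alkenyl coupling proceeds with retention at both partners and completes the (E,E,E)-triene; the tetronic acid is present as its potassium salt, whose C5–H is not acidic, so the stereocentre is not scrambled.

## Compound list

1 | 3-bromofuran | Brc1ccoc1 | starting material
2 | 4-bromofuran-2-carbaldehyde | O=Cc1cc(Br)co1 | starting material
3 | furan-3-yllithium (formed in the flask) | [Li]c1ccoc1 | intermediate
4 | (4-bromofuran-2-yl)(furan-3-yl)methanol, racemic | OC(c1cc(Br)co1)c1ccoc1 | intermediate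
5 | 4-bromo-2-(furan-3-ylmethyl)furan | Brc1coc(Cc2ccoc2)c1 | intermediate
6 | (3-ethoxy-3-oxopropyl)zinc bromide | CCOC(=O)CC[Zn]Br | starting material
7 | ethyl 3-[5-(furan-3-ylmethyl)furan-3-yl]propanoate | CCOC(=O)CCc1coc(Cc2ccoc2)c1 | intermediate
8 | 3-[5-(furan-3-ylmethyl)furan-3-yl]propanal | O=CCCc1coc(Cc2ccoc2)c1 | intermediate
9 | 2-(triphenyl-λ5-phosphanylidene)propanal | CC(C=O)=P(c1ccccc1)(c1ccccc1)c1ccccc1 | starting material
10 | (E)-5-[5-(furan-3-ylmethyl)furan-3-yl]-2-methylpent-2-enal | O=C/C(C)=C/CCc1coc(Cc2ccoc2)c1 | intermediate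
11 | 2-(dichloromethyl)-4,4,5,5-tetramethyl-1,3,2-dioxaborolane | ClC(Cl)B1OC(C)(C)C(C)(C)O1 | starting material
12 | 2-{(1E,3E)-6-[5-(furan-3-ylmethyl)furan-3-yl]-3-methylhexa-1,3-dien-1-yl}-4,4,5,5-tetramethyl-1,3,2-dioxaborolane | CC1(C)OB(/C=C/C(C)=C/CCc2coc(Cc3ccoc3)c2)OC1(C)C | intermediate
13 | prop-2-yn-1-ol | OCC#C | starting material
14 | (E)-{3-[(dimethylalumanyl)oxy]-2-methylprop-1-en-1-yl}dimethylalumane (formed in the flask) | C[Al](C)OC/C(C)=C/[Al](C)C | intermediate
15 | (E)-3-iodo-2-methylprop-2-en-1-ol | OC/C(C)=C/I | intermediate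
16 | (E)-3-bromo-1-iodo-2-methylprop-1-ene | BrC/C(C)=C/I | intermediate
17 | 4-hydroxy-3-methylfuran-2(5H)-one (3-methyltetronic acid) | CC1=C(O)COC1=O | starting material
18 | dilithium 3-methylfuran-2,4-bis(olate) (formed in the flask, aggregated with the chiral dilithium diamide) | Cc1c(O[Li])coc1O[Li] | intermediate
19 | (5S)-4-hydroxy-5-[(E)-3-iodo-2-methylprop-2-en-1-yl]-3-methylfuran-2(5H)-one | CC1=C(O)[C@H](C/C(C)=C/I)OC1=O | intermediate
20 | (5S)-5-{(2E,4E,6E)-9-[5-(furan-3-ylmethyl)furan-3-yl]-2,6-dimethylnona-2,4,6-trien-1-yl}-4-hydroxy-3-methylfuran-2(5H)-one | CC1=C(O)[C@H](C/C(C)=C/C=C/C(C)=C/CCc2coc(Cc3ccoc3)c2)OC1=O | target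

## Step count and risks

Total step count: 10. Longest linear sequence: 7 (steps 1–6, then step 10); the tetronic acid branch is steps 7–9.

The three steps most likely to fail:

**Step 9 (the proposed new method).** The level and sense of induction are unknown, the dianion aggregate may be poorly soluble, and the allylic bromide may N-alkylate the lithium amide. The fallback uses known chemistry (chiral glycolate alkylation, then Dieckmann ring closure); it sets out from 16 and comes back to the route at 19. The lithium enolate of commercial (5R,6R)-5,6-dimethoxy-5,6-dimethyl-1,4-dioxan-2-one (LiN(SiMe3)2, THF, −78 °C) is alkylated with 16 on the face away from the axial 5-methoxy group to give (3S,5R,6R)-3-[(E)-3-iodo-2-methylprop-2-en-1-yl]-5,6-dimethoxy-5,6-dimethyl-1,4-dioxan-2-one F1. Acidic methanolysis (Me3SiCl, MeOH, 23 °C) releases methyl (2S,4E)-2-hydroxy-5-iodo-4-methylpent-4-enoate F2. Acylation ((EtCO)2O, Et3N, DMAP, CH2Cl2, 0 °C) gives methyl (2S,4E)-5-iodo-4-methyl-2-(propanoyloxy)pent-4-enoate F3. Dieckmann cyclisation (LiN(SiMe3)2, 2.2 equiv, THF, −78 → 0 °C, then aq. HCl) builds the tetronic acid ring with retention at the oxygen-bearing carbon and gives 19.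

**Step 2.** The bis-furyl cation can oligomerise or the furans can degrade in acid. The fallback avoids any carbocation; it sets out from 4 and comes back at 5. Oxidation (MnO2, CH2Cl2, 23 °C) gives (4-bromofuran-2-yl)(furan-3-yl)methanone F4. Condensation with 4-methylbenzenesulfonohydrazide (EtOH, cat. AcOH, 60 °C) gives N′-[(4-bromofuran-2-yl)(furan-3-yl)methylidene]-4-methylbenzenesulfonohydrazide F5. Hydroboration of the C=N bond and elimination (catecholborane, CHCl3, 0 °C; then NaOAc·3H2O, 60 °C) gives 5.

**Step 10.** The free tetronate may slow or poison the palladium catalyst, and the triene acid is sensitive during acidic work-up. The fallback couples a masked, neutral tetronate and unmasks last; it sets out from 19 and comes back at 20. O-Methylation (Me3SiCHN2, MeOH–toluene, 0 °C) gives (5S)-5-[(E)-3-iodo-2-methylprop-2-en-1-yl]-4-methoxy-3-methylfuran-2(5H)-one F6. Suzuki–Miyaura coupling with 12 under the conditions of step 10 gives (5S)-5-{(2E,4E,6E)-9-[5-(furan-3-ylmethyl)furan-3-yl]-2,6-dimethylnona-2,4,6-trien-1-yl}-4-methoxy-3-methylfuran-2(5H)-one F7. SN2 demethylation (n-PrSLi, HMPA, 23 °C) gives 20.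

Further compounds
F1 | step 9 | (3S,5R,6R)-3-[(E)-3-iodo-2-methylprop-2-en-1-yl]-5,6-dimethoxy-5,6-dimethyl-1,4-dioxan-2-one | O=C1[C@H](C/C(C)=C/I)O[C@@](C)(OC)[C@](C)(OC)O1
F2 | step 9 | methyl (2S,4E)-2-hydroxy-5-iodo-4-methylpent-4-enoate | COC(=O)[C@@H](O)C/C(C)=C/I
F3 | step 9 | methyl (2S,4E)-5-iodo-4-methyl-2-(propanoyloxy)pent-4-enoate | CCC(=O)O[C@H](C(=O)OC)C/C(C)=C/I
F4 | step 2 | (4-bromofuran-2-yl)(furan-3-yl)methanone | O=C(c1cc(Br)co1)c1ccoc1
F5 | step 2 | N′-[(4-bromofuran-2-yl)(furan-3-yl)methylidene]-4-methylbenzenesulfonohydrazide | Cc1ccc(cc1)S(=O)(=O)NN=C(c1cc(Br)co1)c1ccoc1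
F6 | step 10 | (5S)-5-[(E)-3-iodo-2-methylprop-2-en-1-yl]-4-methoxy-3-methylfuran-2(5H)-one | CC1=C(OC)[C@H](C/C(C)=C/I)OC1=O
F7 | step 10 | (5S)-5-{(2E,4E,6E)-9-[5-(furan-3-ylmethyl)furan-3-yl]-2,6-dimethylnona-2,4,6-trien-1-yl}-4-methoxy-3-methylfuran-2(5H)-one | CC1=C(OC)[C@H](C/C(C)=C/C=C/C(C)=C/CCc2coc(Cc3ccoc3)c2)OC1=O
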